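**Retrosynthetic overview**

1. Ligraminol C (10) ⇒ aldehyde 8: the Z-propenyl C=C on ring B is made last by Wittig ethylidenation of the ring B formyl group.
2. Feature: benzylic C7 (on ring A) carries the acetate, and C8 carries the methyl group and the ether oxygen bonded to C4' of ring B, in a threo (7R,8R) relation. This is the imprint of anti opening of a cis C7–C8 oxirane at C7 followed by arylation of the freed O8.
3. 8 ⇒ cis-epoxide 4 + cesium acetate 5 + 4-fluoro-3-methoxybenzaldehyde 6 in one flask: C7–OAc by SN2 opening, O8–C4' by SNAr para to the formyl group.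
4. 4 ⇒ Z-alkene 3 (Jacobsen–Katsuki epoxidation) ⇒ bromide 1 + (Z)-propenylboronic acid 2 (stereoretentive Suzuki–Miyaura coupling, chosen so that the alkene geometry is bought and not made).
5. Rings A and B are bought; the only ring formed is the oxirane (step 2), and it is opened again in step 3.

Key step: step 3

Remark: labels follow neolignan usage (ring A = 3,4-dimethoxyphenyl, C7 = benzylic carbon, C8 = methyl-bearing carbon, ring B = the aryloxy ring, C4' = its carbon bonded to O8); the SMILES is read as the (7R,8R) threo isomer with a Z propenyl group.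

**Route**

Step 1
Reactants: 1 4-bromo-1,2-dimethoxybenzene; 2 (Z)-prop-1-en-1-ylboronic acid
Product: 3 (Z)-1,2-dimethoxy-4-(prop-1-en-1-yl)benzene
Conditions: Pd(PPh3)4 (3 mol %, zerovalent palladium), K2CO3, degassed DME/H2O, 80 °C
Reagents that add atoms: (Z)-prop-1-en-1-ylboronic acid 2, C/C=C\B(O)O
Why: Suzuki–Miyaura coupling, in which oxidative addition into the C–Br bond, transmetalation of the alkenylboron partner and reductive elimination all proceed with retention at the alkenyl carbon, so the Z geometry of 2 should be carried into 3.

Step 2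
Reactants: 3 (Z)-1,2-dimethoxy-4-(prop-1-en-1-yl)benzene
Product: 4 (2S,3R)-2-(3,4-dimethoxyphenyl)-3-methyloxirane
Conditions: (S,S)-N,N'-bis(3,5-di-tert-butylsalicylidene)-1,2-cyclohexanediaminomanganese chloride (trivalent manganese, 5 mol %), 4-phenylpyridine N-oxide (20 mol %), aq NaOCl (Na2HPO4 buffer, pH 11.3), CH2Cl2, 0 °C; filtration through basic Al2O3
Reagents that add atoms: sodium hypochlorite, [Na+].[O-]Cl
Why: Jacobsen–Katsuki epoxidation, in which the (S,S) complex should deliver oxygen to one face of the cis aryl alkene by side-on approach and so set C7 (S) and C8 (R) together under catalyst control, in the sense this catalyst antipode shows with cis-β-methylstyrene and indene.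

Step 3
Reactants: 4 (2S,3R)-2-(3,4-dimethoxyphenyl)-3-methyloxirane; 5 cesium acetate; 6 4-fluoro-3-methoxybenzaldehyde
Product: 8 (1R,2R)-1-(3,4-dimethoxyphenyl)-2-(4-formyl-2-methoxyphenoxy)propyl acetate, via cesium threo acetoxy alkoxide 7 (not isolated)
Conditions: CsOAc (dried, 1.5 equiv), 6 (3 equiv), 4 Å molecular sieves, dry DMF, 80 °C, 4 added slowly
Reagents that add atoms: cesium acetate 5, CC(=O)[O-].[Cs+]; 4-fluoro-3-methoxybenzaldehyde 6, COc1cc(C=O)ccc1F
Why: Proposed new method: in dry DMF the weakly ion-paired acetate of 5 should attack benzylic C7 of cis-epoxide 4 anti to the C7–O bond (SN2; without acid no free benzylic cation forms), which opens the oxirane to threo alkoxide 7 with C7 inverted from S to R and C8 left as R. Alkoxide 7 should then add to C4' of 6, para to the formyl group, and expel fluoride (addition–elimination SNAr), which forms the O8–C4' ether and removes the alkoxide from the reversible opening equilibrium. The closest known reaction types are the opening of aryl epoxides by carboxylates at the benzylic carbon with inversion and the etherification of secondary alkoxides with 4-fluorobenzaldehydes; their union in one flask through a β-acetoxy alkoxide has not been shown. No ring is formed, and the single new stereocentre, C7, is controlled by the stereospecific backside opening of the enantioenriched cis-epoxide, so the threo relation is inherited from the cis geometry and the catalyst-set configuration of 4. The step needs attack at C7 and not at C8 (C8 attack followed by acetyl shift would lead to the enantiomer), which the weakening of the C7–O bond by electron-rich ring A should ensure, and it needs arylation of O8 although a 1,2-acetyl shift equilibrates 7 with the benzylic C7 alkoxide (Curtin–Hammett situation). The non-benzylic C8 alkoxide is the less hindered and more basic partner for the C–F carbon flanked by the ortho methoxy group, and an excess of 6 with slow addition of 4 should trap it before scrambling.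

Step 4
Reactants: 8 (1R,2R)-1-(3,4-dimethoxyphenyl)-2-(4-formyl-2-methoxyphenoxy)propyl acetate; 9 ethyltriphenylphosphonium bromide
Product: 10 ligraminol C, (1R,2R)-1-(3,4-dimethoxyphenyl)-2-[2-methoxy-4-((Z)-prop-1-en-1-yl)phenoxy]propyl acetate
Conditions: 9 (1.5 equiv), NaN(SiMe3)2 (1.4 equiv), THF, 0 °C; then 8, −78 to 0 °C
Reagents that add atoms: ethyltriphenylphosphonium bromide 9, CC[P+](c1ccccc1)(c1ccccc1)c1ccccc1.[Br-]
Why: Wittig olefination, in which the non-stabilised ethylidene ylide, made lithium-free with the base as the limiting reagent, should add to the aldehyde under kinetic control to give the Z alkene, while at −78 °C the C7 acetate and the two non-enolisable stereocentres should not be touched.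

**Compound list**

1 | 4-bromo-1,2-dimethoxybenzene | COc1ccc(Br)cc1OC | starting material
2 | (Z)-prop-1-en-1-ylboronic acid | C/C=C\B(O)O | starting material
3 | (Z)-1,2-dimethoxy-4-(prop-1-en-1-yl)benzene | C/C=C\c1ccc(OC)c(OC)c1 | intermediate
4 | (2S,3R)-2-(3,4-dimethoxyphenyl)-3-methyloxirane | C[C@H]1O[C@H]1c1ccc(OC)c(OC)c1 | intermediate
5 | cesium acetate | CC(=O)[O-].[Cs+] | starting material
6 | 4-fluoro-3-methoxybenzaldehyde | COc1cc(C=O)ccc1F | starting material
7 | cesium (1R,2R)-1-acetoxy-1-(3,4-dimethoxyphenyl)propan-2-olate | [O-][C@H](C)[C@H](OC(C)=O)c1ccc(OC)c(OC)c1.[Cs+] | intermediate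
8 | (1R,2R)-1-(3,4-dimethoxyphenyl)-2-(4-formyl-2-methoxyphenoxy)propyl acetate | COc1cc(C=O)ccc1O[C@H](C)[C@H](OC(C)=O)c1ccc(OC)c(OC)c1 | intermediate
9 | ethyltriphenylphosphonium bromide | CC[P+](c1ccccc1)(c1ccccc1)c1ccccc1.[Br-] | starting material
10 | ligraminol C | C/C=C\c1ccc(O[C@H](C)[C@H](OC(C)=O)c2ccc(OC)c(OC)c2)c(OC)c1 | target

**Totals**

Total step count: 4. Longest linear sequence: 4 steps (1 → 3 → 4 → 8 → 10).

**Steps most likely to fail**

Step 3 (the proposed new method).
- What may go wrong:
  - Regiochemical leakage: the 1,2-acetyl shift in alkoxide 7 is intramolecular and cannot be outrun, and the benzylic alkoxide may be the more populated one, so arylation at O7 may compete.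
  - Erosion of enantiomeric purity: acetate may attack C8, or the shifted alkoxide may re-close to the antipodal epoxide.
  - Loss of material: acetate may be consumed by the fluoroarene, or the opening may be too slow at a temperature the alkoxide tolerates.
- Fallback (known chemistry): it sets out from bromide 1 and returns to the route at 10. It forms the O8–C4' bond by Mitsunobu inversion of a lactate and sets C7 by substrate-controlled ketone reduction.
  - Methyl (S)-lactate and 4-bromo-2-methoxyphenol (PPh3, DIAD, THF, 0 °C to rt) should give, with inversion at C8, methyl (R)-2-(4-bromo-2-methoxyphenoxy)propanoate F1.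
  - AlMe3 and MeNH(OMe)·HCl in CH2Cl2 convert F1 into (R)-2-(4-bromo-2-methoxyphenoxy)-N-methoxy-N-methylpropanamide F2.
  - Bromide 1 and Mg turnings in THF give (3,4-dimethoxyphenyl)magnesium bromide F3, which adds to F2 at −20 °C to give (R)-2-(4-bromo-2-methoxyphenoxy)-1-(3,4-dimethoxyphenyl)propan-1-one F4. A cold NH4Cl work-up is used so that the enolisable C8 centre keeps its configuration.
  - Reduction with KBH(s-Bu)3 in THF at −78 °C, under non-chelating Felkin–Anh control with hydride anti to the C8–OAr bond, should favour the threo alcohol (1R,2R)-2-(4-bromo-2-methoxyphenoxy)-1-(3,4-dimethoxyphenyl)propan-1-ol F5.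
  - Suzuki–Miyaura coupling of F5 with boronic acid 2 under the conditions of step 1 should give (1R,2R)-1-(3,4-dimethoxyphenyl)-2-[2-methoxy-4-((Z)-prop-1-en-1-yl)phenoxy]propan-1-ol F6.
  - Acetylation (Ac2O, pyridine, DMAP, CH2Cl2) gives 10.

Step 2.
- What may go wrong:
  - Oxygen transfer in two stages allows rotation about C7–C8, so trans-epoxide may form; it would be carried on to the erythro isomer of 8.
  - Facial selection may be incomplete.
  - The electron-rich benzylic epoxide may open or rearrange on acidic surfaces during isolation.
- Fallback (known chemistry): it sets out from bromide 1 and returns at epoxide 4. It takes C8 from the chiral pool and closes the oxirane by SN2 displacement, which cannot give trans-epoxide from the purified threo precursor.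
  - (S)-2-Chloropropanoyl chloride and MeNH(OMe)·HCl (pyridine, CH2Cl2, 0 °C) give (S)-2-chloro-N-methoxy-N-methylpropanamide F7.
  - (3,4-Dimethoxyphenyl)magnesium bromide F3, made from 1 and Mg in THF as above, adds to F7 at −20 °C to give (S)-2-chloro-1-(3,4-dimethoxyphenyl)propan-1-one F8.
  - Reduction with NaBH4 in MeOH/THF at −40 °C, under polar Felkin–Anh (Cornforth) control with hydride anti to the C–Cl bond, should favour the threo chlorohydrin (1S,2S)-2-chloro-1-(3,4-dimethoxyphenyl)propan-1-ol F9. F9 is not acid-labile and can be freed from its erythro isomer by chromatography or crystallisation.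
  - K2CO3 in MeOH then closes the ring by attack of O7 on C8 with inversion to give 4.

Step 4.
- What may go wrong:
  - The cis-selective addition of the ylide to an aryl aldehyde may be incomplete, leaving E isomer that is hard to remove at the last stage.
  - The ylide or residual amide base may attack the C7 acetate.
- Fallback (known chemistry): it sets out from aldehyde 8 and returns at 10. It fixes the geometry in a separable vinyl iodide and brings in the methyl group by cross-coupling.
  - Stork–Zhao olefination with (iodomethyl)triphenylphosphonium iodide and NaN(SiMe3)2 (THF/DMPU, −78 °C) should give (1R,2R)-1-(3,4-dimethoxyphenyl)-2-[4-((Z)-2-iodoethenyl)-2-methoxyphenoxy]propyl acetate F10.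
  - Negishi coupling of F10 with MeZnCl and Pd(PPh3)4 (zerovalent palladium) in THF at room temperature replaces iodine by methyl with retention of the Z geometry and gives 10. The organozinc reagent does not attack the acetate.

**Further compounds**

F1 | step 3 | methyl (R)-2-(4-bromo-2-methoxyphenoxy)propanoate | C[C@@H](Oc1ccc(Br)cc1OC)C(=O)OC
F2 | step 3 | (R)-2-(4-bromo-2-methoxyphenoxy)-N-methoxy-N-methylpropanamide | C[C@@H](Oc1ccc(Br)cc1OC)C(=O)N(C)OC
F3 | step 3 | (3,4-dimethoxyphenyl)magnesium bromide | COc1ccc([Mg]Br)cc1OC
F4 | step 3 | (R)-2-(4-bromo-2-methoxyphenoxy)-1-(3,4-dimethoxyphenyl)propan-1-one | C[C@@H](Oc1ccc(Br)cc1OC)C(=O)c1ccc(OC)c(OC)c1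
F5 | step 3 | (1R,2R)-2-(4-bromo-2-methoxyphenoxy)-1-(3,4-dimethoxyphenyl)propan-1-ol | C[C@@H](Oc1ccc(Br)cc1OC)[C@H](O)c1ccc(OC)c(OC)c1
F6 | step 3 | (1R,2R)-1-(3,4-dimethoxyphenyl)-2-[2-methoxy-4-((Z)-prop-1-en-1-yl)phenoxy]propan-1-ol | C/C=C\c1ccc(O[C@H](C)[C@H](O)c2ccc(OC)c(OC)c2)c(OC)c1
F7 | step 2 | (S)-2-chloro-N-methoxy-N-methylpropanamide | C[C@H](Cl)C(=O)N(C)OC
F8 | step 2 | (S)-2-chloro-1-(3,4-dimethoxyphenyl)propan-1-one | C[C@H](Cl)C(=O)c1ccc(OC)c(OC)c1
F9 | step 2 | (1S,2S)-2-chloro-1-(3,4-dimethoxyphenyl)propan-1-ol | C[C@H](Cl)[C@@H](O)c1ccc(OC)c(OC)c1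
F10 | step 4 | (1R,2R)-1-(3,4-dimethoxyphenyl)-2-[4-((Z)-2-iodoethenyl)-2-methoxyphenoxy]propyl acetate | I/C=C\c1ccc(O[C@H](C)[C@H](OC(C)=O)c2ccc(OC)c(OC)c2)c(OC)c1
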